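**Assumption:** the target SMILES has no stereocentre, so the compound is achiral and the "single enantiomer" is the compound itself. The one stereocentre that appears on the way (the carbinol carbon of 3) is formed racemic and is erased in step 2. The route is a plan from known reaction types and has not been run.

## Retrosynthetic overview

1. Target 6 ⇐ tetramethyl ether 4 by global O-demethylation as the last step.
2. 4 ⇐ carbinol 3 by reductive removal of the benzylic hydroxyl.
3. 3 ⇐ key C–C disconnection of the central CH(OH)–CH2 bond: a benzyl carbanion equivalent (N–H hydrazone 2) plus aldehyde 1, so both carbons come from aldehyde carbons.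
4. 2 ⇐ 1 + hydrazine; 1 is commercial 3-bromo-4,5-dimethoxybenzaldehyde.
5. No ring is formed: both arene rings are bought intact in 1, with the Br and O pattern already in place.

## Route

**Step 1**
Reactants: 1 3-bromo-4,5-dimethoxybenzaldehyde (two molecules: one converted in the flask to its hydrazone, one used as the aldehyde)
Product: 3 rac-1,2-bis(3-bromo-4,5-dimethoxyphenyl)ethan-1-ol, via hydrazone 2 (not isolated)
Conditions: (a) 1 (1.2 equiv), N2H4·H2O (1.25 equiv), THF, rt, 1 h; (b) 1 (1.0 equiv), [RuCl2(p-cymene)]2 (1.5 mol%), dmpe (3 mol%), K3PO4 (25 mol%), CsF (1.0 equiv), THF, 45 °C, 12 h, N2 atmosphere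
Reagents that add atoms: hydrazine monohydrate, NN.O (adds nitrogen to intermediate 2 only; it leaves as N2 before 3)
Why: The N–H hydrazone 2, bound to the divalent ruthenium centre, acts as a benzyl carbanion equivalent and adds through a six-membered transition state to the aldehyde carbon of a second molecule of 1, after which base-mediated loss of N2 leaves the CH2 group (ruthenium-catalysed carbonyl-umpolung addition of a hydrazone to an aldehyde, Wolff–Kishner-type); the carbinol stereocentre forms as a racemate and is removed in step 2.

**Step 2**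
Reactants: 3 rac-1,2-bis(3-bromo-4,5-dimethoxyphenyl)ethan-1-ol
Product: 4 1,2-bis(3-bromo-4,5-dimethoxyphenyl)ethane
Conditions: Et3SiH (3 equiv), CF3CO2H (10 equiv), CH2Cl2, 0 °C to rt
Reagents that add atoms: none
Why: Acid ionises the benzylic alcohol to a cation stabilised by the para-methoxy group and Et3SiH traps it by hydride transfer (ionic hydrogenation), a reduction that leaves the aryl bromides and methyl ethers untouched and also returns any stilbene formed by elimination to the same cation.

**Step 3**
Reactants: 4 1,2-bis(3-bromo-4,5-dimethoxyphenyl)ethane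
Product: 6 target bibenzyl 1,2-bis(3-bromo-4,5-dihydroxyphenyl)ethane, via bis(bromodioxaborole) 5 (not isolated)
Conditions: BBr3 (6 equiv, 1 M in CH2Cl2), CH2Cl2, −78 °C to rt, 12 h; then H2O, 0 °C, work-up under argon
Reagents that add atoms: boron tribromide, BrB(Br)Br (adds boron and bromine to intermediate 5 only; none of its atoms remain in 6)
Why: BBr3 coordinates each ether oxygen and bromide removes the methyl group by SN2 (Lewis-acid ether cleavage), giving the cyclic catechol bromoboronate 5 that water hydrolyses to the free catechols, while aryl bromides and the saturated bridge are inert.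

## Compound list

1 | 3-bromo-4,5-dimethoxybenzaldehyde (5-bromoveratraldehyde) | COc1cc(C=O)cc(Br)c1OC | starting material
2 | (E)-(3-bromo-4,5-dimethoxybenzylidene)hydrazine (N-unsubstituted hydrazone of 1) | N/N=C/c1cc(Br)c(OC)c(OC)c1 | intermediate (not isolated)
3 | rac-1,2-bis(3-bromo-4,5-dimethoxyphenyl)ethan-1-ol | OC(Cc1cc(Br)c(OC)c(OC)c1)c1cc(Br)c(OC)c(OC)c1 | intermediate
4 | 1,2-bis(3-bromo-4,5-dimethoxyphenyl)ethane | COc1cc(CCc2cc(OC)c(OC)c(Br)c2)cc(Br)c1OC | intermediate
5 | 1,2-bis(2,4-dibromo-1,3,2-benzodioxaborol-6-yl)ethane | BrB1Oc2cc(CCc3cc(Br)c4OB(Br)Oc4c3)cc(Br)c2O1 | intermediate (not isolated)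
6 | 1,2-bis(3-bromo-4,5-dihydroxyphenyl)ethane (achiral) | Oc1cc(CCc2cc(O)c(O)c(Br)c2)cc(Br)c1O | target

## Step count and risk

Total step count: 3. Longest linear sequence: 3 steps (1 → 3 → 4 → 6).

**Most likely to fail, in order:**

**Step 1 (key coupling).** The risks are azine formation between 2 and 1, low electrophilicity of the electron-rich aldehyde, and simple Wolff–Kishner reduction of 2 to the toluene. The fallback sets out from compound 1 and comes back at compound 3. Aldehyde 1 is dimerised through its acyl anion equivalent (Breslow intermediate) with 3-benzyl-5-(2-hydroxyethyl)-4-methylthiazolium chloride (10 mol%) and Et3N in EtOH at 80 °C, giving the benzoin rac-1,2-bis(3-bromo-4,5-dimethoxyphenyl)-2-hydroxyethan-1-one F1. Zinc dust in AcOH at 80 °C removes the α-hydroxyl to give the deoxybenzoin 1,2-bis(3-bromo-4,5-dimethoxyphenyl)ethan-1-one F2. NaBH4 in MeOH at 0 °C reduces the ketone to carbinol 3, and the route continues with step 2.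

**Step 2 (ionic deoxygenation).** The cation is only moderately stabilised (meta-Br, twisted para-OMe), so the reaction may stop at the trifluoroacetate or the stilbene, or give Friedel–Crafts oligomers. The fallback sets out from compound 3 and comes back at compound 4. Carbinol 3 is dehydrated on purpose with catalytic TsOH·H2O in refluxing toluene (Dean–Stark) to (E)-1,2-bis(3-bromo-4,5-dimethoxyphenyl)ethene F3. The alkene is then saturated by diimide, generated from TsNHNH2 and NaOAc in refluxing DME/H2O, which does not touch aryl bromides, giving 4.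

**Step 3 (global demethylation).** The risks are incomplete cleavage of the hindered 4-methoxy groups flanked by bromine, and air oxidation of the bis-catechol during aqueous work-up. The fallback sets out from compound 4 and comes back at compound 6. Reductive demethylation with Et3SiH (5 equiv) and B(C6F5)3 (5 mol%) in CH2Cl2 at rt, with loss of methane, gives the isolable, air-stable silyl ether 1,2-bis[3-bromo-4,5-bis(triethylsilyloxy)phenyl]ethane F4. This can be chromatographed and is then desilylated with HCl in MeOH at rt under argon to give 6.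

## Further compounds

F1 | step 1 | rac-1,2-bis(3-bromo-4,5-dimethoxyphenyl)-2-hydroxyethan-1-one | COc1cc(C(O)C(=O)c2cc(OC)c(OC)c(Br)c2)cc(Br)c1OC
F2 | step 1 | 1,2-bis(3-bromo-4,5-dimethoxyphenyl)ethan-1-one | COc1cc(CC(=O)c2cc(OC)c(OC)c(Br)c2)cc(Br)c1OC
F3 | step 2 | (E)-1,2-bis(3-bromo-4,5-dimethoxyphenyl)ethene | COc1cc(/C=C/c2cc(OC)c(OC)c(Br)c2)cc(Br)c1OC
F4 | step 3 | 1,2-bis[3-bromo-4,5-bis(triethylsilyloxy)phenyl]ethane | CC[Si](CC)(CC)Oc1cc(CCc2cc(O[Si](CC)(CC)CC)c(O[Si](CC)(CC)CC)c(Br)c2)cc(Br)c1O[Si](CC)(CC)CC
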